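## Analysis of the target

Target 13 is a fully substituted imidazole: N1 carries a methyl group, C2 an exocyclic NH, C4 a hydroxy(4-methoxyphenyl)methyl group and C5 a 4-methoxybenzyl group. The exocyclic nitrogen is bound to C4 of a second five-membered ring, a 1-methylimidazole-2,5-dione, so that an acylamidine results; this ring is the dehydrated adduct of a 2-aminoimidazole with the C4 carbonyl of 1-methylparabanic acid. The only stereocentre is the carbinol carbon on imidazole C4; ranking OH > imidazol-4-yl (N,C,C) > 4-methoxyphenyl (C,C,C) > H makes it R, and there is no second stereo-element to relate it to. This carbinol sits between an anisyl ring and an electron-rich aminoimidazole and should ionise easily under acid, so it has to be made late and kept away from acid. The dioxoimidazole ring is imide-like and open to hydrazine, hydroxide and unselective hydride, so it has to be attached after any such reagent has been used. The hard part is the cyclic guanidine N1(CH3)–C2(N)–N3: its three nitrogens are similar, yet the methyl must sit on the nitrogen next to the benzyl-bearing C5, and the unsubstituted N3 must sit next to C4. The plan rests on this guanidine unit and on the C4/C5 pair, whose substituents (an aroyl-level carbon on C4, a CH2-aryl on C5) map onto the two different carbonyls of a 1,4-diarylbutane-1,3-dione.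

## Retrosynthetic reasoning

**13 to 12.** The last bond made is the C–H bond of the carbinol. Cutting it turns the stereocentre into the aryl ketone of 12, the oxidation level that the ring construction delivers anyway. The reduction is placed last because the carbinol is the most fragile group, and because the acylamidine of 12 draws electron density from the imidazole and so makes the product less prone to ionise. The forward step has to reduce a ketone with two flat (hetero)aryl groups with control of the face, and must leave the imide carbonyls and the amidine alone.

**12 to 9 and 10.** The exocyclic N–C bond of the acylamidine is cut, giving 2-aminoimidazole 9 and 1-methylparabanic acid 10. Amine 9 has a single primary amino group, so the imidazole side needs no regiochemical decision. The decision lies in 10, where the carbonyl next to N–H (C4) must react and not C5 or C2. Making this bond only after the amine has been unmasked keeps the imide-like ring away from the hydrazinolysis.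

**9 to 8.** Three carbons are put back between the amino nitrogen and N3 of 9, which gives the imidazo[1,2-a]pyrimidinium salt 8. In 8 the three guanidine nitrogens are no longer alike: one bears methyl, one is the bridgehead, and one is a nitrogen of the six-membered ring. The forward reaction, a hydrazinolysis, has to take the three-carbon bridge out again without touching the ketone.

**8 to 4 and 5.** In 8 the bonds from the bridgehead nitrogen to C3 and from N1 to C2 are cut; these are N3–C4 and N1–C5 of the later imidazole. This leaves N-methylpyrimidin-2-amine 5 and the 2-bromo-1,3-diketone 4. The cut is made here because 5 already holds the whole guanidine with the methyl group fixed on one nitrogen, and because its two ring nitrogens are equivalent. The forward reaction must alkylate a ring nitrogen at the brominated carbon and then close the N-methylamino group onto the benzyl ketone, not onto the aroyl ketone.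

**4 to 3.** The C–Br bond of 4 is cut to give diketone 3, whose central carbon is its most nucleophilic site, so the halogen can be placed there without a directing or protecting group.

**3 to 1 and 2.** Diketone 3 is cut at the bond between the central CH2 and the benzyl ketone carbon, giving 4'-methoxyacetophenone 1 as the enolate partner and methyl 4-methoxyphenylacetate 2 as the acyl donor. Both are cheap, and the pairing puts the aryl ketone and the benzyl ketone in place in one step.

## Alternatives that were turned down

Alternative 1: carbonylative arylation of a preformed core. The C4–C(=O) and C(=O)–aryl bonds are cut together. The 2-amino-1-methylimidazole core of creatinine A1 is taken to the 4-bromo-5-(4-methoxybenzyl) formamidine A2. A palladium–phosphine catalysed carbonylative Suzuki–Miyaura coupling of A2 with 4-methoxyphenylboronic acid A3 under carbon monoxide A4 would then give ketone A5.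
- For it: the N-methyl/2-amino pattern comes with A1, so there is no nitrogen regiochemistry to solve at all. On this point it is stronger than the chosen route, which has to earn the pattern through a temporary ring. The three-component coupling is also convergent.
- Against it: A2 is an electron-rich, ortho-substituted heteroaryl bromide, and oxidative addition to zerovalent palladium is slow and is slowed further by A4. The formamidine and the ring nitrogen can bind the metal, and direct coupling without carbonyl insertion is a likely side path.
- Step economy: reaching A2 needs C5 benzylation of A1, conversion of the ring carbonyl into the bromide and protection. After A5 the protecting group must come off, and the amidine formation and the same difficult ketone reduction remain.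
- Comparison: the chosen route reaches the same ketone level directly from diketone 3, without a transition metal and in fewer steps.

Alternative 2: alkyne carboamination of a propargyl guanidine. The N1–C5 bond and the CH2–aryl bond are cut. (R)-4-Methoxymandelic acid A6 is taken through the silyloxy aldehyde A7 to propargyl guanidine A8, which would undergo palladium-catalysed aminopalladation and arylation with 4-methoxyphenyl triflate A9 and, after a proton shift, give imidazole A10.
- For it: the stereocentre is bought, so no reduction of a ketone between two aryl-type groups is needed. In principle this is the stronger answer to the stereochemical problem. The tether also fixes which nitrogen ends next to C5.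
- Against it: aldehyde A7 is configurationally fragile, because its stereocentre is both benzylic and alpha to the formyl group. The carbinol C–H of A8 stays activated until the proton shift has made the ring aromatic, and it must survive an alkoxide base at high temperature without epimerisation or loss of silanolate.
- Step economy: two protecting groups (silyl ether and sulfonyl) must be removed from A10 before the amidine can be made, and the linear sequence is roughly twice as long.
- Comparison: the chosen route needs six steps and no protecting groups, and creates the stereocentre at the very end when nothing later can erase it. The price is reliance on catalyst control.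

Alternative 3: ring transformation of an oxadiazole. The N3–C4 bond is cut. Diketone 3 is condensed with 3-amino-5-methyl-1,2,4-oxadiazole A11 to give enaminone A12. An alkoxide base then triggers a Boulton–Katritzky rearrangement: the enaminone carbon attacks ring N2 as the O–N bond breaks, giving 2-acetamidoimidazole A13.
- For it: no halogenation is needed, and the rearrangement is irreversible because a weak N–O bond is traded for an aromatic imidazole and an amide. It starts from the same diketone 3.
- Against it: A13 is an N–H imidazole. The methyl group must be added afterwards and must choose between two ring nitrogens and the acetamide nitrogen, with the wanted nitrogen the one crowded by the benzyl group. This is exactly the differentiation problem the target poses.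
- Further drawbacks: A11 is a very weak nucleophile, so formation of A12 is forcing and faces the same choice between the two carbonyls. The acetyl group of A13 must be removed in an extra step.
- Comparison: in the chosen route the methyl group is on nitrogen before the ring closes, and the sequence is at least two steps shorter.

Key step: step 3

Assumption: the induction in step 6 is modelled by analogy with aryl alkyl ketones and ortho-substituted benzophenones, with the unhindered anisyl ring next to the η6-arene of the catalyst. The ligand enantiomer is chosen to deliver the (R)-carbinol.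

## Route

Step 1
Reactants: 1 4'-methoxyacetophenone; 2 methyl 4-methoxyphenylacetate
Product: 3 1,4-bis(4-methoxyphenyl)butane-1,3-dione
Conditions: 1 (2.1 equiv), LiN(SiMe3)2 (2.1 equiv), THF, −78 °C; then 2 (1.0 equiv), −78 °C to rt; 1 M HCl
Reagents that add atoms: none
Why: Crossed Claisen condensation; the lithium enolate of 1 is preformed so that no free ketone is left for aldol reaction, and the second equivalent of enolate deprotonates the product, whose chelated lithium diketonate is the thermodynamic sink and pulls the equilibria forward.

Step 2
Reactants: 3 1,4-bis(4-methoxyphenyl)butane-1,3-dione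
Product: 4 2-bromo-1,4-bis(4-methoxyphenyl)butane-1,3-dione (racemic, partly enolised)
Conditions: NBS (1.0 equiv), CH2Cl2, 0 °C
Reagents that add atoms: N-bromosuccinimide, O=C1CCC(=O)N1Br
Why: Electrophilic alpha-bromination of a 1,3-diketone through its enol; the central carbon of the enolised diketone is far more nucleophilic than the benzylic CH2 or the anisole rings, and the monobromide is less enolised, which should stop the reaction after one bromine.

Step 3
Reactants: 4 2-bromo-1,4-bis(4-methoxyphenyl)butane-1,3-dione; 5 N-methylpyrimidin-2-amine
Product: 8 3-(4-methoxybenzoyl)-2-(4-methoxybenzyl)-1-methylimidazo[1,2-a]pyrimidin-1-ium bromide, via N-alkylpyrimidinium bromide 6 (not isolated), via bicyclic hemiaminal bromide 7 (not isolated)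
Conditions: MeCN, 4 Å molecular sieves, 80 °C; Et2O precipitation
Reagents that add atoms: none
Why: Chichibabin-type cyclocondensation of a 2-aminoazine with an alpha-halo carbonyl compound, in its known variants with 2-halo-1,3-dicarbonyls (3-acyl products) and with 2-(alkylamino)pyrimidines (1-alkyl azinium salts). A ring nitrogen of 5, the more nucleophilic end of the amidine unit, displaces bromide from the central carbon of 4 by SN2 to give salt 6 and so forms the later N3–C4 bond; the two ring nitrogens of 5 are equivalent, so this step has no regiochemical choice. The N-methylamino nitrogen then adds to the neighbouring benzyl ketone in a 5-exo-trig closure to hemiaminal 7 (the later N1–C5 bond), and dehydration, helped by the acidic C–H between the cationic ring nitrogen and the aroyl group, gives the aromatic bicyclic cation 8. One ring is closed and no stereocentre remains, since the centres of 6 and 7 are erased on aromatisation. The selectivity needed is between the two ketones, because both closures are 5-exo-trig; the benzyl ketone is not conjugated and is the more electrophilic, whereas the 4-methoxybenzoyl carbonyl is deactivated as a vinylogous ester by the para-methoxy group, so addition there should be slower and more easily reversed. The cationic product cannot be alkylated again, and full dehydration to 8 removes the ring–chain equilibrium of 7 that could otherwise allow a Dimroth-type shift of the methyl position in the next step.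

Step 4
Reactants: 8 3-(4-methoxybenzoyl)-2-(4-methoxybenzyl)-1-methylimidazo[1,2-a]pyrimidin-1-ium bromide
Product: 9 [2-amino-5-(4-methoxybenzyl)-1-methyl-1H-imidazol-4-yl](4-methoxyphenyl)methanone
Conditions: N2H4·H2O (5 equiv), MeCN, 80 °C
Reagents that add atoms: none
Why: Hydrazinolysis of an imidazo[1,2-a]pyrimidinium salt (ring opening and ring closure on the three-carbon unit): hydrazine adds to the electron-poor CH positions next to the two nitrogens of the six-membered ring and carries the three carbons away as pyrazole, freeing N3 and the 2-amino group. The ketone, once released, is a push–pull carbonyl conjugated with N1 and should resist hydrazone formation.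

Step 5
Reactants: 9 [2-amino-5-(4-methoxybenzyl)-1-methyl-1H-imidazol-4-yl](4-methoxyphenyl)methanone; 10 1-methylparabanic acid
Product: 12 4-{[4-(4-methoxybenzoyl)-5-(4-methoxybenzyl)-1-methyl-1H-imidazol-2-yl]amino}-1-methyl-1H-imidazole-2,5-dione, via O-trimethylsilyl imidate 11 (not isolated)
Conditions: 10, N,O-bis(trimethylsilyl)acetamide (1.2 equiv), MeCN, 80 °C; evaporate; then 9, toluene, 110 °C
Reagents that add atoms: none
Why: Silyl-mediated amidine formation by addition–elimination on an O-silyl imidate: silylation of the N–H of 10 gives imidate 11, whose silyloxy-bearing C4 is activated by the adjacent C5 carbonyl and is far more electrophilic than the urea-type C2. The primary amine of 9 adds there, trimethylsilanol leaves, and tautomerisation gives the conjugated acylamidine 12.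

Step 6
Reactants: 12 4-{[4-(4-methoxybenzoyl)-5-(4-methoxybenzyl)-1-methyl-1H-imidazol-2-yl]amino}-1-methyl-1H-imidazole-2,5-dione
Product: 13 4-({4-[(R)-hydroxy(4-methoxyphenyl)methyl]-5-(4-methoxybenzyl)-1-methyl-1H-imidazol-2-yl}amino)-1-methyl-1H-imidazole-2,5-dione
Conditions: RuCl(p-cymene)(TsDPEN) (3 mol %, antipode that gives the (R)-carbinol), HCO2H/Et3N (1:1), DMF, 35 °C; neutral work-up
Reagents that add atoms: none
Why: Noyori–Ikariya asymmetric transfer hydrogenation of an unsymmetrical diaryl-type ketone; the outer-sphere Ru–H/N–H transfer is selective for the ketone over the imide carbonyls and the amidine. The unhindered anisyl ring is expected to lie next to the η6-arene (CH/π contact) and the ortho-substituted imidazolyl group away from it, which with the appropriate ligand enantiomer should deliver hydride to the face that gives the (R)-carbinol. The amine-rich formate medium avoids the acid that would ionise the product.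

## Compound list

1 | 4'-methoxyacetophenone | COc1ccc(C(C)=O)cc1 | starting material
2 | methyl 4-methoxyphenylacetate | COC(=O)Cc1ccc(OC)cc1 | starting material
3 | 1,4-bis(4-methoxyphenyl)butane-1,3-dione | COc1ccc(CC(=O)CC(=O)c2ccc(OC)cc2)cc1 | intermediate
4 | 2-bromo-1,4-bis(4-methoxyphenyl)butane-1,3-dione (racemic) | COc1ccc(CC(=O)C(Br)C(=O)c2ccc(OC)cc2)cc1 | intermediate
5 | N-methylpyrimidin-2-amine | CNc1ncccn1 | starting material
6 | 1-[1,4-bis(4-methoxyphenyl)-1,3-dioxobutan-2-yl]-2-(methylamino)pyrimidin-1-ium bromide (racemic, not isolated) | CNc1nccc[n+]1C(C(=O)Cc2ccc(OC)cc2)C(=O)c2ccc(OC)cc2.[Br-] | intermediate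
7 | 2-hydroxy-3-(4-methoxybenzoyl)-2-(4-methoxybenzyl)-1-methyl-2,3-dihydro-1H-imidazo[1,2-a]pyrimidin-4-ium bromide (mixture of stereoisomers, not isolated) | CN1C(O)(Cc2ccc(OC)cc2)C(C(=O)c2ccc(OC)cc2)[n+]2cccnc12.[Br-] | intermediate
8 | 3-(4-methoxybenzoyl)-2-(4-methoxybenzyl)-1-methylimidazo[1,2-a]pyrimidin-1-ium bromide | C[N+]1=C2N=CC=CN2C(C(=O)c2ccc(OC)cc2)=C1Cc1ccc(OC)cc1.[Br-] | intermediate
9 | [2-amino-5-(4-methoxybenzyl)-1-methyl-1H-imidazol-4-yl](4-methoxyphenyl)methanone | COc1ccc(Cc2c(C(=O)c3ccc(OC)cc3)nc(N)n2C)cc1 | intermediate
10 | 1-methylparabanic acid (1-methylimidazolidine-2,4,5-trione) | CN1C(=O)NC(=O)C1=O | starting material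
11 | 1-methyl-4-(trimethylsilyloxy)-1H-imidazole-2,5-dione (not isolated) | CN1C(=O)N=C(O[Si](C)(C)C)C1=O | intermediate
12 | 4-{[4-(4-methoxybenzoyl)-5-(4-methoxybenzyl)-1-methyl-1H-imidazol-2-yl]amino}-1-methyl-1H-imidazole-2,5-dione | COc1ccc(Cc2c(C(=O)c3ccc(OC)cc3)nc(NC3=NC(=O)N(C)C3=O)n2C)cc1 | intermediate
13 | 4-({4-[(R)-hydroxy(4-methoxyphenyl)methyl]-5-(4-methoxybenzyl)-1-methyl-1H-imidazol-2-yl}amino)-1-methyl-1H-imidazole-2,5-dione | COc1ccc(Cc2c([C@H](O)c3ccc(OC)cc3)nc(NC3=NC(=O)N(C)C3=O)n2C)cc1 | target

## Step count and risk

Total steps: 6. Longest linear sequence: 6 steps (1 or 2 to 13); 5 and 10 are bought and enter at steps 3 and 5.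

**Step 3 (key step).** Three things may go wrong.
- The N-methylamino group may close onto the aroyl carbonyl instead of the benzyl ketone. Both closures form a five-membered ring, and only the difference in carbonyl electrophilicity separates them.
- Bromine may be transferred from 4 to the aminopyrimidine, since a bromine between two carbonyls is electrophilic. This would return 3 and consume 5.
- Dehydration of hemiaminal 7 may stall, and material carried forward at that stage could open and reclose in step 4 so that the methyl group ends on the exocyclic nitrogen.

The fallback removes the second ketone from the annulation and installs the aryl ketone afterwards. It sets out from 2 and 5 and returns at 9.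
- The lithium enolate of N-methoxy-N-methylacetamide (LiN(iPr)2, THF, −78 °C) is acylated by ester 2 to give N-methoxy-4-(4-methoxyphenyl)-N-methyl-3-oxobutanamide F1.
- Bromination with NBS gives 2-bromo-N-methoxy-4-(4-methoxyphenyl)-N-methyl-3-oxobutanamide F2.
- Heating F2 with 5 in MeCN can close only onto the single ketone, giving 3-[methoxy(methyl)carbamoyl]-2-(4-methoxybenzyl)-1-methylimidazo[1,2-a]pyrimidin-1-ium bromide F3.
- Hydrazinolysis of F3 gives 2-amino-N-methoxy-5-(4-methoxybenzyl)-N,1-dimethyl-1H-imidazole-4-carboxamide F4.
- Excess 4-MeOC6H4MgBr in THF converts the Weinreb amide of F4 into ketone 9.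

This sequence also keeps a ketone out of the hydrazine step.

**Step 6.** Facial discrimination may be poor, because both groups on the carbonyl are flat (hetero)aryl rings and the assignment of which one sits next to the arene ligand is a model, not a certainty. The chelating imidazole N3/amidine pair may also slow the ruthenium catalyst, and any acid would ionise the product and erode its configuration. The fallback replaces asymmetric catalysis by resolution with recycling; it sets out from 12 and returns at 13.
- Reduction of 12 with the racemic form of the same catalyst gives the racemic carbinol F5.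
- Preparative chromatography on a chiral stationary phase separates 13 from its (S)-enantiomer F6.
- The (S)-enantiomer F6 is oxidised with MnO2 in CH2Cl2 back to 12 and reduced again.

The absolute configuration would be confirmed on the resolved material, for example by Mosher ester analysis.

**Step 4.** Hydrazine may condense with the aryl ketone while that ketone is still activated by the cationic bicycle. A hydrazinyl group formed on the six-membered ring may also be captured by the ketone before the ring is cleaved. The fallback accepts the condensation and removes it afterwards; it sets out from 8 and returns at 9. Salt 8 is treated with a large excess of N2H4·H2O so that ring cleavage and condensation both go to completion, giving [2-amino-5-(4-methoxybenzyl)-1-methyl-1H-imidazol-4-yl](4-methoxyphenyl)methanone hydrazone F7. Hydrazone F7 is then exchanged with acetone and catalytic TsOH in aqueous THF, which transfers the hydrazine unit to acetone and releases 9.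

**Step 5.** The addition–elimination may be slow, because the 4-aroyl group lowers the nucleophilicity of the amine of 9, and long heating would degrade imidate 11. The fallback makes the amidine at the carbinol level, where the amine is as nucleophilic as in a simple 2-amino-4,5-dialkylimidazole; it sets out from 9 and returns at 13.
- Transfer hydrogenation of 9 under the conditions of step 6, with the ligand enantiomer selected for this product, gives (R)-[2-amino-5-(4-methoxybenzyl)-1-methyl-1H-imidazol-4-yl](4-methoxyphenyl)methanol F8.
- Silylation of F8 with tBuMe2SiCl and imidazole in DMF gives the silyl ether F9.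
- Condensation of F9 with imidate 11 in toluene at 110 °C gives the silyl-protected amidine F10.
- Bu4NF in THF at 0 °C releases 13 from F10.

The weak point of this order is that the carbinol centre must survive the hot condensation, which is why it is not the first choice.

## Further compounds

F1 | step 3 | N-methoxy-4-(4-methoxyphenyl)-N-methyl-3-oxobutanamide | COc1ccc(CC(=O)CC(=O)N(C)OC)cc1
F2 | step 3 | 2-bromo-N-methoxy-4-(4-methoxyphenyl)-N-methyl-3-oxobutanamide (racemic) | COc1ccc(CC(=O)C(Br)C(=O)N(C)OC)cc1
F3 | step 3 | 3-[methoxy(methyl)carbamoyl]-2-(4-methoxybenzyl)-1-methylimidazo[1,2-a]pyrimidin-1-ium bromide | C[N+]1=C2N=CC=CN2C(C(=O)N(C)OC)=C1Cc1ccc(OC)cc1.[Br-]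
F4 | step 3 | 2-amino-N-methoxy-5-(4-methoxybenzyl)-N,1-dimethyl-1H-imidazole-4-carboxamide | COc1ccc(Cc2c(C(=O)N(C)OC)nc(N)n2C)cc1
F5 | step 6 | racemic 4-({4-[hydroxy(4-methoxyphenyl)methyl]-5-(4-methoxybenzyl)-1-methyl-1H-imidazol-2-yl}amino)-1-methyl-1H-imidazole-2,5-dione | COc1ccc(Cc2c(C(O)c3ccc(OC)cc3)nc(NC3=NC(=O)N(C)C3=O)n2C)cc1
F6 | step 6 | 4-({4-[(S)-hydroxy(4-methoxyphenyl)methyl]-5-(4-methoxybenzyl)-1-methyl-1H-imidazol-2-yl}amino)-1-methyl-1H-imidazole-2,5-dione | COc1ccc(Cc2c([C@@H](O)c3ccc(OC)cc3)nc(NC3=NC(=O)N(C)C3=O)n2C)cc1
F7 | step 4 | [2-amino-5-(4-methoxybenzyl)-1-methyl-1H-imidazol-4-yl](4-methoxyphenyl)methanone hydrazone (E/Z mixture) | COc1ccc(Cc2c(C(=NN)c3ccc(OC)cc3)nc(N)n2C)cc1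
F8 | step 5 | (R)-[2-amino-5-(4-methoxybenzyl)-1-methyl-1H-imidazol-4-yl](4-methoxyphenyl)methanol | COc1ccc(Cc2c([C@H](O)c3ccc(OC)cc3)nc(N)n2C)cc1
F9 | step 5 | 4-[(R)-(tert-butyldimethylsilyloxy)(4-methoxyphenyl)methyl]-5-(4-methoxybenzyl)-1-methyl-1H-imidazol-2-amine | COc1ccc(Cc2c([C@H](O[Si](C)(C)C(C)(C)C)c3ccc(OC)cc3)nc(N)n2C)cc1
F10 | step 5 | 4-({4-[(R)-(tert-butyldimethylsilyloxy)(4-methoxyphenyl)methyl]-5-(4-methoxybenzyl)-1-methyl-1H-imidazol-2-yl}amino)-1-methyl-1H-imidazole-2,5-dione | COc1ccc(Cc2c([C@H](O[Si](C)(C)C(C)(C)C)c3ccc(OC)cc3)nc(NC3=NC(=O)N(C)C3=O)n2C)cc1
A1 | alternative 1 | creatinine (2-amino-1-methyl-1,5-dihydro-4H-imidazol-4-one) | CN1CC(=O)N=C1N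
A2 | alternative 1 | N'-[4-bromo-5-(4-methoxybenzyl)-1-methyl-1H-imidazol-2-yl]-N,N-dimethylformamidine | CN(C)/C=N/c1nc(Br)c(Cc2ccc(OC)cc2)n1C
A3 | alternative 1 | 4-methoxyphenylboronic acid | COc1ccc(B(O)O)cc1
A4 | alternative 1 | carbon monoxide | [C-]#[O+]
A5 | alternative 1 | N'-[4-(4-methoxybenzoyl)-5-(4-methoxybenzyl)-1-methyl-1H-imidazol-2-yl]-N,N-dimethylformamidine | CN(C)/C=N/c1nc(C(=O)c2ccc(OC)cc2)c(Cc2ccc(OC)cc2)n1C
A6 | alternative 2 | (R)-4-methoxymandelic acid | O=C(O)[C@H](O)c1ccc(OC)cc1
A7 | alternative 2 | (R)-2-(tert-butyldimethylsilyloxy)-2-(4-methoxyphenyl)acetaldehyde | O=C[C@H](O[Si](C)(C)C(C)(C)C)c1ccc(OC)cc1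
A8 | alternative 2 | N-{1-[(R)-(tert-butyldimethylsilyloxy)(4-methoxyphenyl)methyl]prop-2-yn-1-yl}-N'-methyl-N''-[2-(trimethylsilyl)ethylsulfonyl]guanidine (propargylic centre unassigned) | CNC(=NS(=O)(=O)CC[Si](C)(C)C)NC(C#C)[C@H](O[Si](C)(C)C(C)(C)C)c1ccc(OC)cc1
A9 | alternative 2 | 4-methoxyphenyl trifluoromethanesulfonate | COc1ccc(OS(=O)(=O)C(F)(F)F)cc1
A10 | alternative 2 | N-{4-[(R)-(tert-butyldimethylsilyloxy)(4-methoxyphenyl)methyl]-5-(4-methoxybenzyl)-1-methyl-1H-imidazol-2-yl}-2-(trimethylsilyl)ethanesulfonamide | C[Si](C)(C)CCS(=O)(=O)Nc1nc([C@H](O[Si](C)(C)C(C)(C)C)c2ccc(OC)cc2)c(Cc2ccc(OC)cc2)n1C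
A11 | alternative 3 | 3-amino-5-methyl-1,2,4-oxadiazole | Cc1nc(N)no1
A12 | alternative 3 | (Z)-1,4-bis(4-methoxyphenyl)-3-[(5-methyl-1,2,4-oxadiazol-3-yl)amino]but-2-en-1-one | COc1ccc(C/C(Nc2noc(C)n2)=C/C(=O)c2ccc(OC)cc2)cc1
A13 | alternative 3 | N-[4-(4-methoxybenzoyl)-5-(4-methoxybenzyl)-1H-imidazol-2-yl]acetamide | CC(=O)Nc1nc(C(=O)c2ccc(OC)cc2)c(Cc2ccc(OC)cc2)[nH]1
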